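The ten-membered carbocycle is disconnected at C9–C10 (germacrane numbering). C9 is an allylic carbinol bonded to C10, the substituted carbon of the ring olefin C1=C10, so intramolecular Nozaki–Hiyama–Kishi addition of a (Z)-C10 vinyl iodide to a C9 aldehyde should create this bond, the ring and the C9 stereocentre in one operation, without base, so that the α-methylene lactone and C8 survive. The seco precursor carries the finished 6,12-lactone, an 8-O-triethylsilyl ether and a 14-O-silyl ether. Its C6–C8 stereotriad comes from D-arabinitol, whose two identical arms are told apart by trans-selective lactonisation; the side chain is built by Claisen rearrangement.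

Key step: step 18

Remark: germacrane numbering is used for all intermediates (ring C1–C10, lactone carbons C11–C13, C14 on C10, C15 on C4; H7 is α), and D-arabinitol is taken as the commercially available pentitol.

Step 1
Reactants: 1 D-arabinitol
Product: 2 1,2:4,5-di-O-isopropylidene-D-arabinitol
Conditions: 2-methoxypropene (2.2 equiv), TsOH·H2O (cat.), DMF, 0 °C; Et3N
Reagents that add atoms: 2-methoxypropene, COC(C)=C
Why: Kinetically controlled acetal formation begins at the primary hydroxyls and closes onto the adjacent secondary ones, so the two terminal dioxolanes should form and leave only O3 free, with no stereocentre touched.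

Step 2
Reactants: 2 1,2:4,5-di-O-isopropylidene-D-arabinitol
Product: 3 bis[(4R)-2,2-dimethyl-1,3-dioxolan-4-yl]methanone
Conditions: DMP (the triacetoxy periodinane), NaHCO3, CH2Cl2, 0 °C → rt
Reagents that add atoms: none
Why: Periodinane oxidation of the only free (secondary) alcohol under buffered, non-epimerising conditions should give the C2-symmetric ketone, in which the two dioxolane arms are equivalent.

Step 3
Reactants: 3 bis-dioxolanyl ketone; 4 ethyl (triphenylphosphoranylidene)acetate
Product: 5 ethyl 3,3-bis[(4S)-2,2-dimethyl-1,3-dioxolan-4-yl]prop-2-enoate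
Conditions: toluene, 90 °C
Reagents that add atoms: ethyl (triphenylphosphoranylidene)acetate, CCOC(=O)C=P(c1ccccc1)(c1ccccc1)c1ccccc1
Why: Wittig olefination of the electron-poor α,α'-dialkoxy ketone with a stabilised ylide introduces C11 and C12, and because both substituents on the ketone carbon are identical no E/Z isomers can arise.

Step 4
Reactants: 5 bis-dioxolanyl enoate
Product: 6 ethyl 3,3-bis[(4S)-2,2-dimethyl-1,3-dioxolan-4-yl]propanoate
Conditions: H2 (1 atm), 10% Pd/C, EtOAc, rt
Reagents that add atoms: none
Why: Catalytic hydrogenation of the trisubstituted enoate should be clean, and since the new sp3 carbon (C7) carries two identical arms it is not yet a stereocentre, so no facial selectivity is needed.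

Step 5
Reactants: 6 bis-dioxolanyl propanoate
Product: 8 (4R,5S)-4-[(4S)-2,2-dimethyl-1,3-dioxolan-4-yl]-5-(hydroxymethyl)oxolan-2-one, via trans-lactone triol 7 (not isolated)
Conditions: 1 M HCl–THF (1:1), 50 °C; evaporate from toluene; then 2,2-dimethoxypropane, CSA (cat.), acetone, rt; Et3N
Reagents that add atoms: 2,2-dimethoxypropane, COC(C)(C)OC
Why: Acid-catalysed acetal hydrolysis and reversible γ-lactonisation followed by acetonide formation on the single remaining 1,2-diol: C7 becomes a stereocentre here under thermodynamic control, the five-membered lactone being expected to close onto the arm that puts the C5 and C8 substituents trans (H6 β, H7 α), while C6 and C8 are carried over unchanged from D-arabinitol.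

Step 6
Reactants: 8 lactone acetonide alcohol
Product: 9 (2S,3R)-3-[(4S)-2,2-dimethyl-1,3-dioxolan-4-yl]-5-oxooxolane-2-carbaldehyde
Conditions: DMP, NaHCO3, CH2Cl2, 0 °C → rt; used crude
Reagents that add atoms: none
Why: Periodinane oxidation of the primary alcohol gives the C5 aldehyde without base, so the adjacent C6 centre should not epimerise.

Step 7
Reactants: 9 lactone aldehyde; 10 isopropenylmagnesium bromide
Product: 11 (4R,5S)-4-[(4S)-2,2-dimethyl-1,3-dioxolan-4-yl]-5-(1-hydroxy-2-methylprop-2-en-1-yl)oxolan-2-one (both C5 carbinol epimers)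
Conditions: THF, −78 °C; AcOH quench at −78 °C
Reagents that add atoms: isopropenylmagnesium bromide, CC(=C)[Mg]Br
Why: Grignard 1,2-addition is much faster to the aldehyde than to the lactone at −78 °C and adds C4, C3 and C15; the C5 carbinol centre forms without control, which does not matter because C5 becomes sp2 in step 8.

Step 8
Reactants: 11 isopropenyl carbinol; 12 ethyl vinyl ether
Product: 14 (4E)-4-methyl-5-(lactone)pent-4-enal with C6 C7 C8 as in 8, via allyl vinyl ether 13 (not isolated)
Conditions: Hg(OAc)2 (0.3 equiv), ethyl vinyl ether (solvent), reflux; concentrate; toluene, 135 °C, sealed tube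
Reagents that add atoms: ethyl vinyl ether, CCOC=C
Why: Mercury-catalysed transvinylation and Claisen rearrangement through a chair in which the bulky lactone-bearing substituent on C5 sits equatorial should form C2–C3 and the (E)-C4=C5 olefin from either C5 epimer, delivering C1 as the aldehyde.

Step 9
Reactants: 14 C1 aldehyde; 15 (triphenylphosphoranylidene)acetaldehyde
Product: 16 (E,E)-dienal: (2E,6E)-enal with C14 as CHO and C6 C7 C8 as in 8
Conditions: toluene, 80 °C
Reagents that add atoms: (triphenylphosphoranylidene)acetaldehyde, O=CC=P(c1ccccc1)(c1ccccc1)c1ccccc1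
Why: Wittig reaction with the stabilised formyl ylide should give the (E)-enal, adding C10 and C14.

Step 10
Reactants: 16 enal
Product: 17 (Z)-C10 iodoenal (iodine on C10, cis to C2)
Conditions: I2, DMAP (cat.), K2CO3, THF–H2O (1:1), rt
Reagents that add atoms: iodine, II
Why: Amine-catalysed α-iodination of the enal (conjugate addition of DMAP, iodination of the enolate, loss of DMAP) should give the (Z)-2-iodoenal, which places iodine on C10 and cis to C2, the geometry the ring olefin needs.

Step 11
Reactants: 17 iodoenal
Product: 18 (Z)-2-iodo allylic alcohol (free C14 hydroxyl)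
Conditions: NaBH4, CeCl3·7H2O, MeOH, −40 °C
Reagents that add atoms: none
Why: Luche 1,2-reduction of the enal leaves the lactone, the vinyl iodide and both olefins untouched and creates no stereocentre.

Step 12
Reactants: 18 iodo allylic alcohol
Product: 19 14-O-tert-butyldiphenylsilyl ether
Conditions: t-BuPh2SiCl, imidazole, CH2Cl2, rt
Reagents that add atoms: tert-butyl(chloro)diphenylsilane, CC(C)(C)[Si](Cl)(c1ccccc1)c1ccccc1
Why: Standard silylation of the primary allylic alcohol; this silyl group is chosen because it must outlast the acidic acetonide cleavage in step 15 and the triethylsilyl removal in step 20.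

Step 13
Reactants: 19 silyl ether lactone
Product: 21 11-(dimethylaminomethyl) lactone (Mannich base), via lithium enolate 20 (not isolated)
Conditions: LiN(SiMe3)2, THF, −78 °C; then dimethylmethylideneammonium iodide, −78 °C → rt
Reagents that add atoms: dimethylmethylideneammonium iodide, C=[N+](C)C.[I-]
Why: Mannich aminomethylation of the lactone enolate, the only acidic site, installs C13; the C11 centre formed (expected trans to the C7 substituent) is removed again in step 14.

Step 14
Reactants: 21 Mannich base
Product: 23 α-methylene lactone acetonide, via trimethylammonium iodide 22 (not isolated)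
Conditions: MeI, CH2Cl2, rt; then sat. aq. NaHCO3, EtOAc, rt
Reagents that add atoms: none
Why: N-Methylation and base-induced β-elimination of trimethylamine (Hofmann-type, E1cB) give the exocyclic C11=C13 olefin under conditions too mild to touch the other groups.

Step 15
Reactants: 23 α-methylene lactone acetonide
Product: 24 8,9-diol
Conditions: AcOH–H2O–THF (3:1:1), 45 °C
Reagents that add atoms: none
Why: Acid hydrolysis of the terminal acetonide, which the tert-butyldiphenylsilyl ether, the vinyl iodide and the α-methylene lactone should all tolerate.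

Step 16
Reactants: 24 8,9-diol
Product: 25 8,9-bis(triethylsilyl) ether
Conditions: Et3SiOTf, 2,6-lutidine, CH2Cl2, −78 → 0 °C
Reagents that add atoms: triethylsilyl trifluoromethanesulfonate, CC[Si](CC)(CC)OS(=O)(=O)C(F)(F)F
Why: Exhaustive silylation with a silyl triflate and a non-nucleophilic base, which avoids any regioselective protection of the diol.

Step 17
Reactants: 25 bis(triethylsilyl) ether
Product: 26 seco C9 aldehyde with (Z)-C10 vinyl iodide, intact α-methylene lactone, 8-O-triethylsilyl and 14-O-tert-butyldiphenylsilyl ethers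
Conditions: (COCl)2, DMSO, CH2Cl2, −78 → −40 °C; Et3N, −78 → 0 °C
Reagents that add atoms: none
Why: Under Swern conditions the activated sulfonium reagent should attack only the unhindered primary triethylsilyl ether, which is cleaved and oxidised to the C9 aldehyde in the same flask while the secondary 8-O-silyl ether survives, and the short, cold exposure to Et3N should leave C8 unepimerised.

Step 18
Reactants: 26 seco aldehyde vinyl iodide
Product: 28 9α-hydroxy-8β-(triethylsilyloxy)-14-(tert-butyldiphenylsilyloxy)germacra-1(10),4,11(13)-trien-6α,12-olide (C2 and C9 cis on C1=C10; 4E), via vinylchromium dichloride 27 (not isolated)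
Conditions: CrCl2 (15 equiv), NiCl2 (0.1 equiv), degassed DMSO–THF (3:1), 3 mM, slow addition of 26, rt; aq. NH4Cl
Reagents that add atoms: none
Why: Divalent chromium reduces the NiCl2 to zerovalent nickel, which undergoes oxidative addition at the vinylic C10–I bond without loss of olefin geometry; transfer of the vinyl group to trivalent chromium then gives vinylchromium 27, whose carbon–chromium bond adds across the C9 aldehyde (intramolecular Nozaki–Hiyama–Kishi reaction). The closest known reaction type is the nickel/chromium-mediated macrocyclisation of ω-formyl vinyl iodides to medium-ring allylic alcohols. The ten-membered ring closes by a 10-exo-trig attack of C10 on the C9 carbonyl, and because C2 and iodine are cis in 26 the ring olefin C1=C10 is formed directly with C2 and C9 on the same side. The new C9 stereocentre is set by substrate control from C8 within the cyclic transition state: the chromium-bound oxygen and the bulky 8β-silyloxy group can both point outward only when they are trans, which should favour the 9α-alcohol, although the open-chain Felkin–Anh preference of α-silyloxy aldehydes points the other way. The step needs chemoselectivity for the aldehyde over the lactone carbonyl and the α-methylene acceptor, which the low basicity and strict 1,2-reactivity of organochromium reagents should secure, and ring closure over oligomerisation, which slow addition at high dilution should secure.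

Step 19
Reactants: 28 macrocyclic 9α-alcohol
Product: 29 9α-acetate
Conditions: Ac2O, pyridine, DMAP (cat.), CH2Cl2, 0 °C → rt
Reagents that add atoms: acetic anhydride, CC(=O)OC(C)=O
Why: DMAP-catalysed acylation of the secondary allylic alcohol with retention at C9.

Step 20
Reactants: 29 9α-acetate
Product: 30 9α-acetoxy-8β-hydroxy 14-silyl ether
Conditions: PPTS, MeOH–CH2Cl2 (1:1), 0 °C → rt
Reagents that add atoms: none
Why: Mild acid solvolysis removes the secondary triethylsilyl ether far faster than the primary tert-butyldiphenylsilyl ether, and the acidic medium should suppress acetyl migration from O9 to O8.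

Step 21
Reactants: 30 8β-alcohol; 31 methacrylic anhydride
Product: 32 9α-acetoxy-8β-methacryloyloxy 14-silyl ether
Conditions: Et3N, DMAP, CH2Cl2, 0 °C
Reagents that add atoms: methacrylic anhydride, CC(=C)C(=O)OC(=O)C(C)=C
Why: Nucleophile-catalysed esterification of the 8β-hydroxyl with excess anhydride at low temperature should outrun acetyl migration from O9 and proceeds with retention at C8.

Step 22
Reactants: 32 diester silyl ether
Product: 33 9α-acetoxy-14-hydroxy-8β-methacryloyloxy germacranolide
Conditions: HF·pyridine, pyridine, THF, 0 °C → rt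
Reagents that add atoms: none
Why: Fluoride-mediated desilylation under buffered acidic conditions frees the C14 hydroxyl without touching the three esters or the Michael acceptors.

Step 23
Reactants: 33 C14 allylic alcohol
Product: 34 CNP0403553.1
Conditions: activated MnO2, CH2Cl2, rt
Reagents that add atoms: none
Why: MnO2 oxidises only the primary allylic alcohol, giving the C14 enal under neutral conditions with no change at any stereocentre or olefin.

Compound list

1 | D-arabinitol (D-arabitol) | OC[C@@H](O)C(O)[C@H](O)CO | starting material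
2 | 1,2:4,5-di-O-isopropylidene-D-arabinitol (bis[(4R)-2,2-dimethyl-1,3-dioxolan-4-yl]methanol) | OC([C@H]1COC(C)(C)O1)[C@H]1COC(C)(C)O1 | intermediate
3 | bis[(4R)-2,2-dimethyl-1,3-dioxolan-4-yl]methanone (C2-symmetric) | O=C([C@H]1COC(C)(C)O1)[C@H]1COC(C)(C)O1 | intermediate
4 | ethyl (triphenylphosphoranylidene)acetate | CCOC(=O)C=P(c1ccccc1)(c1ccccc1)c1ccccc1 | starting material
5 | ethyl 3,3-bis[(4S)-2,2-dimethyl-1,3-dioxolan-4-yl]prop-2-enoate | CCOC(=O)C=C([C@H]1COC(C)(C)O1)[C@H]1COC(C)(C)O1 | intermediate
6 | ethyl 3,3-bis[(4S)-2,2-dimethyl-1,3-dioxolan-4-yl]propanoate (C7 not a stereocentre) | CCOC(=O)CC([C@H]1COC(C)(C)O1)[C@H]1COC(C)(C)O1 | intermediate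
7 | (4R,5S)-4-[(1S)-1,2-dihydroxyethyl]-5-(hydroxymethyl)oxolan-2-one (trans-lactone triol) | OC[C@@H](O)[C@H]1CC(=O)O[C@@H]1CO | intermediate (not isolated)
8 | (4R,5S)-4-[(4S)-2,2-dimethyl-1,3-dioxolan-4-yl]-5-(hydroxymethyl)oxolan-2-one | CC1(C)OC[C@@H](O1)[C@H]1CC(=O)O[C@@H]1CO | intermediate
9 | (2S,3R)-3-[(4S)-2,2-dimethyl-1,3-dioxolan-4-yl]-5-oxooxolane-2-carbaldehyde | CC1(C)OC[C@@H](O1)[C@H]1CC(=O)O[C@@H]1C=O | intermediate
10 | isopropenylmagnesium bromide | CC(=C)[Mg]Br | starting material
11 | (4R,5S)-4-[(4S)-2,2-dimethyl-1,3-dioxolan-4-yl]-5-(1-hydroxy-2-methylprop-2-en-1-yl)oxolan-2-one, both epimers at the carbinol carbon C5 | CC1(C)OC[C@@H](O1)[C@H]1CC(=O)O[C@@H]1C(O)C(C)=C | intermediate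
12 | ethyl vinyl ether | CCOC=C | starting material
13 | vinyl ether of 11 at O5 (allyl vinyl ether, both C5 epimers) | CC1(C)OC[C@@H](O1)[C@H]1CC(=O)O[C@@H]1C(OC=C)C(C)=C | intermediate (not isolated)
14 | (4E)-4-methyl-5-(lactone)pent-4-enal: trans-lactone of 8 carrying the (E)-C4=C5 olefin and C1 as aldehyde; C6, C7, C8 as in 8 | CC1(C)OC[C@@H](O1)[C@H]1CC(=O)O[C@@H]1/C=C(\C)CCC=O | intermediate
15 | (triphenylphosphoranylidene)acetaldehyde | O=CC=P(c1ccccc1)(c1ccccc1)c1ccccc1 | starting material
16 | (2E,6E)-6-methyl-7-(lactone)hepta-2,6-dienal (C14 aldehyde, (E)-C1=C10, (E)-C4=C5; C6, C7, C8 as in 8) | CC1(C)OC[C@@H](O1)[C@H]1CC(=O)O[C@@H]1/C=C(\C)CC/C=C/C=O | intermediate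
17 | (2Z,6E)-2-iodo analogue of 16 (iodine on C10, cis to C2) | CC1(C)OC[C@@H](O1)[C@H]1CC(=O)O[C@@H]1/C=C(\C)CC/C=C(\I)C=O | intermediate
18 | (2Z,6E)-2-iodo-6-methyl-7-(lactone)hepta-2,6-dien-1-ol (free C14 hydroxyl; C6, C7, C8 as in 8) | CC1(C)OC[C@@H](O1)[C@H]1CC(=O)O[C@@H]1/C=C(\C)CC/C=C(\I)CO | intermediate
19 | 14-O-tert-butyldiphenylsilyl ether of 18 | CC1(C)OC[C@@H](O1)[C@H]1CC(=O)O[C@@H]1/C=C(\C)CC/C=C(\I)CO[Si](c1ccccc1)(c1ccccc1)C(C)(C)C | intermediate
20 | lithium enolate of lactone 19 (C11=C12–OLi) | CC1(C)OC[C@@H](O1)[C@H]1C=C(O[Li])O[C@@H]1/C=C(\C)CC/C=C(\I)CO[Si](c1ccccc1)(c1ccccc1)C(C)(C)C | intermediate (not isolated)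
21 | 11-(dimethylaminomethyl) derivative of 19 (Mannich base; C11 configuration immaterial, expected trans to the C7 substituent) | CC1(C)OC[C@@H](O1)[C@H]1C(CN(C)C)C(=O)O[C@@H]1/C=C(\C)CC/C=C(\I)CO[Si](c1ccccc1)(c1ccccc1)C(C)(C)C | intermediate
22 | trimethylammonium iodide of 21 | CC1(C)OC[C@@H](O1)[C@H]1C(C[N+](C)(C)C)C(=O)O[C@@H]1/C=C(\C)CC/C=C(\I)CO[Si](c1ccccc1)(c1ccccc1)C(C)(C)C.[I-] | intermediate (not isolated)
23 | α-methylene lactone acetonide (C11=C13 in place; 8,9-O-isopropylidene; (Z)-C10 iodide; 14-O-silyl) | CC1(C)OC[C@@H](O1)[C@H]1C(=C)C(=O)O[C@@H]1/C=C(\C)CC/C=C(\I)CO[Si](c1ccccc1)(c1ccccc1)C(C)(C)C | intermediate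
24 | 8,9-diol of 23 | OC[C@@H](O)[C@H]1C(=C)C(=O)O[C@@H]1/C=C(\C)CC/C=C(\I)CO[Si](c1ccccc1)(c1ccccc1)C(C)(C)C | intermediate
25 | 8,9-bis(triethylsilyl) ether of 24 | CC[Si](CC)(CC)OC[C@@H](O[Si](CC)(CC)CC)[C@H]1C(=C)C(=O)O[C@@H]1/C=C(\C)CC/C=C(\I)CO[Si](c1ccccc1)(c1ccccc1)C(C)(C)C | intermediate
26 | seco C9 aldehyde: 8-O-triethylsilyl, (Z)-C10 vinyl iodide, 14-O-tert-butyldiphenylsilyl, intact trans α-methylene lactone, (E)-C4=C5 | O=C[C@@H](O[Si](CC)(CC)CC)[C@H]1C(=C)C(=O)O[C@@H]1/C=C(\C)CC/C=C(\I)CO[Si](c1ccccc1)(c1ccccc1)C(C)(C)C | intermediate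
27 | C10 vinylchromium dichloride derived from 26 (trivalent chromium in place of iodine, geometry retained) | O=C[C@@H](O[Si](CC)(CC)CC)[C@H]1C(=C)C(=O)O[C@@H]1/C=C(\C)CC/C=C(\[Cr](Cl)Cl)CO[Si](c1ccccc1)(c1ccccc1)C(C)(C)C | intermediate (not isolated)
28 | 9α-hydroxy-8β-(triethylsilyloxy)-14-(tert-butyldiphenylsilyloxy)germacra-1(10),4,11(13)-trien-6α,12-olide (C2/C9 cis on C1=C10, 4E, H7 α) | CC[Si](CC)(CC)O[C@H]1[C@H]2C(=C)C(=O)O[C@@H]2/C=C(\C)CC/C=C(/CO[Si](c3ccccc3)(c3ccccc3)C(C)(C)C)[C@@H]1O | intermediate
29 | 9α-acetate of 28 | CC[Si](CC)(CC)O[C@H]1[C@H]2C(=C)C(=O)O[C@@H]2/C=C(\C)CC/C=C(/CO[Si](c3ccccc3)(c3ccccc3)C(C)(C)C)[C@@H]1OC(C)=O | intermediate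
30 | 9α-acetoxy-8β-hydroxy-14-(tert-butyldiphenylsilyloxy)germacra-1(10),4,11(13)-trien-6α,12-olide | O[C@H]1[C@H]2C(=C)C(=O)O[C@@H]2/C=C(\C)CC/C=C(/CO[Si](c3ccccc3)(c3ccccc3)C(C)(C)C)[C@@H]1OC(C)=O | intermediate
31 | methacrylic anhydride | CC(=C)C(=O)OC(=O)C(C)=C | starting material
32 | 9α-acetoxy-8β-methacryloyloxy-14-(tert-butyldiphenylsilyloxy)germacra-1(10),4,11(13)-trien-6α,12-olide | C=C(C)C(=O)O[C@H]1[C@H]2C(=C)C(=O)O[C@@H]2/C=C(\C)CC/C=C(/CO[Si](c3ccccc3)(c3ccccc3)C(C)(C)C)[C@@H]1OC(C)=O | intermediate
33 | 9α-acetoxy-14-hydroxy-8β-methacryloyloxygermacra-1(10),4,11(13)-trien-6α,12-olide | C=C(C)C(=O)O[C@H]1[C@H]2C(=C)C(=O)O[C@@H]2/C=C(\C)CC/C=C(/CO)[C@@H]1OC(C)=O | intermediate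
34 | CNP0403553.1: 9α-acetoxy-8β-methacryloyloxy-14-oxogermacra-1(10),4,11(13)-trien-6α,12-olide (C2/C9 cis on C1=C10, formally E because CHO outranks C9; 4E) | C=C(C)C(=O)O[C@H]1[C@H]2C(=C)C(=O)O[C@@H]2/C=C(\C)CC/C=C(/C=O)[C@@H]1OC(C)=O | target

Total step count: 23. Longest linear sequence: 23 steps (1 → 34); all other reactants are commercial.

Steps most likely to fail

Step 18. What may go wrong is poor facial selectivity at the C9 carbonyl during ring closure, the open-chain preference of the α-silyloxy aldehyde overriding the ring bias so that the 9β-alcohol predominates. The fallback sets out from 26: the cyclisation is run as before and its product of opposite C9 configuration, the 9β-alcohol F1, is taken on. A Mitsunobu reaction with acetic acid (PPh3, diisopropyl azodicarboxylate, toluene, 0 °C → rt) should displace the activated allylic hydroxyl with inversion and give the 9α-acetate directly. The route is rejoined at 29 with no additional step.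

Step 5. What may go wrong is insufficient discrimination between the two diastereotopic arms in the equilibrating lactonisation, so that the cis-lactone closed onto the other arm forms in comparable amount. The fallback replaces thermodynamic by kinetic control and sets out from enoate 5. Aqueous acid (1 M HCl, THF, 50 °C) removes both acetals, and only the arm cis to the ester can close, which should give the butenolide triol F2. 2,2-Dimethoxypropane with CSA in acetone then caps the remaining 1,2-diol to give the butenolide acetonide F3. Hydroxyl-directed hydrogenation with [Ir(cod)(PCy3)(py)]PF6 under H2 in CH2Cl2 should deliver hydrogen to C7 from the face of the C5 hydroxymethyl group, which places the C8 arm trans to it. The route is rejoined at 8.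

Step 8. What may go wrong is incomplete transvinylation of the hindered secondary alcohol and erosion of olefin geometry in the rearrangement of the unsubstituted vinyl ether. The fallback sets out from 11: heating with N,N-dimethylacetamide dimethyl acetal in xylene (140 °C) effects an Eschenmoser–Claisen rearrangement, in which the amino substituent of the ketene N,O-acetal enforces the chair with the C5 substituent equatorial. This should give the (E)-γ,δ-unsaturated dimethylamide F4. Cp2Zr(H)Cl in THF at rt then reduces the tertiary amide to the aldehyde in the presence of the lactone, and the route is rejoined at 14.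

Further compounds

F1 | step 18 | 9β-hydroxy-8β-(triethylsilyloxy)-14-(tert-butyldiphenylsilyloxy)germacra-1(10),4,11(13)-trien-6α,12-olide (C9 epimer of 28) | CC[Si](CC)(CC)O[C@H]1[C@H]2C(=C)C(=O)O[C@@H]2/C=C(\C)CC/C=C(/CO[Si](c3ccccc3)(c3ccccc3)C(C)(C)C)[C@H]1O
F2 | step 5 | (5S)-4-[(1S)-1,2-dihydroxyethyl]-5-(hydroxymethyl)furan-2(5H)-one (butenolide triol) | OC[C@@H](O)C1=CC(=O)O[C@@H]1CO
F3 | step 5 | (5S)-4-[(4S)-2,2-dimethyl-1,3-dioxolan-4-yl]-5-(hydroxymethyl)furan-2(5H)-one (butenolide acetonide) | CC1(C)OC[C@@H](O1)C1=CC(=O)O[C@@H]1CO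
F4 | step 8 | (4E)-N,N,4-trimethyl-5-(lactone)pent-4-enamide (dimethylamide analogue of 14; C6, C7, C8 as in 8) | CC1(C)OC[C@@H](O1)[C@H]1CC(=O)O[C@@H]1/C=C(\C)CCC(=O)N(C)C
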